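**Retrosynthetic overview**

1. Numbering used below (hydroazulene): C1–C3 are the cyclopentene carbons (C3 bears CH3), C3a/C8a the ring-fusion carbons, C4 and C7 the ring carbinols, C5 the side-chain carbon, C8 the exocyclic-methylene carbon; side chain C1′ (CH–CH3), C2′ (CH–OAc), C3′, C4′ (CH–OH). Enabling feature: C8 of the seven-membered ring is a masked ketone, so the trans ring-fusion carbons C8a and C3a are the α- and β-carbons of a cyclohept-2-enone whose γ-carbon C4 carries oxygen anti to the C3a substituent.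
2. Key disconnection: C8a–C1 and C3a–C3 are made together by a three-component union of enone 12, an isopropenyl nucleophile (to C3a) and allyl iodide (to C8a); the cyclopentene is then closed at C2=C3 by ring-closing metathesis.
3. Enone 12 comes from cycloheptene: asymmetric allylic alkylation sets C5; a temporary cis-fused γ-lactone relays C5 to C4–O and, by convex-face protonation, to C1′; allylic oxidation installs the C8 ketone.
4. After the annulation: C7–OH by enolate hydroxylation, C8 methylenation, then the side chain by Felkin-selective Mukaiyama aldol (C2′), acetylation and CBS reduction (C4′).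
5. Ring order: seven-membered ring (purchased) → temporary lactone (opened again) → cyclopentene (last ring).

Key step: step 9

Remark on the chemistry: the SMILES is read as a trans-fused hydroazulene (3a-H and 8a-H on opposite faces) with C4–OH cis to the C5 side chain and trans to C7–OH; the route is built for this configuration, (3aR,4S,5R,7S,8aS,1′S,2′S,4′R) in the numbering above.

**Route**

Step 1
Reactants: 1 cycloheptene
Product: 2 (±)-cyclohept-2-en-1-yl benzoate
Conditions: PhCO3tBu, CuBr (5 mol %), MeCN, 80 °C (alkene in excess)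
Reagents that add atoms: tert-butyl perbenzoate, CC(C)(C)OOC(=O)c1ccccc1
Why: Copper-catalysed allylic acyloxylation (Kharasch–Sosnovsky reaction) of the symmetrical alkene should give the racemic allylic benzoate in one step; no stereocontrol is needed because step 2 is enantioconvergent.

Step 2
Reactants: 2 (±)-cyclohept-2-en-1-yl benzoate; 3 dimethyl 2-methylpropanedioate
Product: 4 dimethyl 2-[(1S)-cyclohept-2-en-1-yl]-2-methylpropanedioate
Conditions: [Pd(C3H5)Cl]2 (2.5 mol %), (1R,2R)-N,N′-bis[2-(diphenylphosphino)benzoyl]cyclohexane-1,2-diamine (7.5 mol %), NaH, (n-C6H13)4NBr, CH2Cl2, 0 °C → rt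
Reagents that add atoms: none
Why: Palladium-catalysed asymmetric allylic alkylation: both enantiomers of 2 ionize to the same meso π-allyl complex of divalent palladium and the chiral diphosphine steers the malonate to one terminus, setting C5 (S in 4, which becomes 5R in the target); the (R,R) ligand is chosen from the established sense of induction for cycloalkenyl esters, and the mirror-image ligand would give the opposite series.

Step 3
Reactants: 4 dimethyl 2-[(1S)-cyclohept-2-en-1-yl]-2-methylpropanedioate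
Product: 5 2-[(1S)-cyclohept-2-en-1-yl]propanoic acid (both C2 epimers)
Conditions: KOH, MeOH/H2O, reflux; aq. HCl; then neat, 160 °C
Reagents that add atoms: water (as hydroxide), O
Why: Saponification and thermal decarboxylation of the quaternary malonate (malonic ester synthesis) should give the propanoic acid; C1′ forms without control here, which is acceptable because it is reset in step 5.

Step 4
Reactants: 5 2-[(1S)-cyclohept-2-en-1-yl]propanoic acid (both C2 epimers)
Product: 7 (3aR,8aR)-3-methyl-3,3a,4,5,6,8a-hexahydro-2H-cyclohepta[b]furan-2-one (both C3 epimers), via phenylselanyl lactone 6 (not isolated)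
Conditions: PhSeCl, CH2Cl2, −78 °C; then 30% H2O2, pyridine, 0 °C → rt
Reagents that add atoms: none
Why: Phenylselenolactonization (5-exo, anti addition) delivers the carboxylate oxygen to C4 on the face of the C5 substituent, so the cis-fused γ-lactone fixes C4–O cis to the side chain, and selenoxide syn-elimination away from the oxygen-bearing carbon then places the double bond at C3a=C8a.

Step 5
Reactants: 7 (3aR,8aR)-3-methyl-3,3a,4,5,6,8a-hexahydro-2H-cyclohepta[b]furan-2-one (both C3 epimers)
Product: 9 (3S,3aR,8aR)-3-methyl-3,3a,4,5,6,8a-hexahydro-2H-cyclohepta[b]furan-2-one, via lithium enolate 8 (not isolated)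
Conditions: LiN(iPr)2, THF, −78 °C; then 2,6-di-tert-butyl-4-methylphenol, −78 °C
Reagents that add atoms: none
Why: Deprotonation gives a planar lactone enolate and kinetic protonation by the bulky phenol should occur from the convex face of the cis-fused bicycle, which puts the methyl group on the concave face and converges both epimers to the (S)-C1′ configuration.

Step 6
Reactants: 9 (3S,3aR,8aR)-3-methyl-3,3a,4,5,6,8a-hexahydro-2H-cyclohepta[b]furan-2-one
Product: 10 (1R,7R)-7-[(2S)-1-hydroxypropan-2-yl]cyclohept-2-en-1-ol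
Conditions: LiAlH4, THF, 0 °C
Reagents that add atoms: none
Why: Hydride reduction of the lactone liberates the C4 hydroxyl and the primary C2′ hydroxyl quickly enough that the α-methyl stereocentre should not epimerize.

Step 7
Reactants: 10 (1R,7R)-7-[(2S)-1-hydroxypropan-2-yl]cyclohept-2-en-1-ol
Product: 11 bis(tert-butyldimethylsilyl) ether of 10
Conditions: TBSOTf (2.5 equiv), 2,6-lutidine, CH2Cl2, −78 → 0 °C
Reagents that add atoms: tert-butyldimethylsilyl trifluoromethanesulfonate, CC(C)(C)[Si](C)(C)OS(=O)(=O)C(F)(F)F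
Why: Silyl triflate silylation protects both hydroxyls in one operation; the C4 silyl ether later serves as the directing γ-substituent of the enone.

Step 8
Reactants: 11 bis(tert-butyldimethylsilyl) ether of 10
Product: 12 (4R,5R)-4-[(tert-butyldimethylsilyl)oxy]-5-[(2S)-1-[(tert-butyldimethylsilyl)oxy]propan-2-yl]cyclohept-2-en-1-one
Conditions: CrO3, 3,5-dimethylpyrazole, CH2Cl2, −20 °C
Reagents that add atoms: chromium trioxide, O=[Cr](=O)=O
Why: Allylic C–H oxidation with the CrO3·3,5-dimethylpyrazole complex should convert the unhindered allylic CH2 (C8) to the ketone while the hindered, silyloxy-bearing C4–H is spared, giving the γ-silyloxy enone.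

Step 9
Reactants: 12 (4R,5R)-4-[(tert-butyldimethylsilyl)oxy]-5-[(2S)-1-[(tert-butyldimethylsilyl)oxy]propan-2-yl]cyclohept-2-en-1-one; 13 isopropenylmagnesium bromide; 14 allyl iodide
Product: 16 (2S,3R,4S,5R)-2-allyl-4-[(tert-butyldimethylsilyl)oxy]-5-[(2S)-1-[(tert-butyldimethylsilyl)oxy]propan-2-yl]-3-(prop-1-en-2-yl)cycloheptan-1-one, via bromomagnesium enolate 15 (not isolated)
Conditions: 13 (1.3 equiv), CuBr·SMe2 (20 mol %), THF, −78 → −40 °C; then HMPA, 14 (3 equiv), −40 → 0 °C
Reagents that add atoms: none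
Why: Copper-catalysed 1,4-addition of the isopropenyl Grignard reagent to the γ-silyloxy enone gives a regiodefined bromomagnesium enolate that is C-allylated in the same flask, a tandem conjugate addition–enolate alkylation of the kind long used for vicinal difunctionalization of γ-silyloxy cycloalkenones with alkenyl copper reagents and allylic halides. No ring closes in this step: C3 arrives with the nucleophile and C1 with the electrophile, and the cyclopentene is closed in step 10. C3a is set by attack anti to the C4 silyloxy group and the cis C5 branch, which occupy the same face; C8a is set by allylation anti to the new isopropenyl group, which gives the trans ring-fusion relationship directly. The step needs 1,4- over 1,2-addition, secured by copper catalysis, and C-allylation at C8a before the enolate equilibrates toward C7, secured by the reactive allyl iodide, HMPA, low temperature and the absence of any activating group at C7. Should some cis isomer form, C8a is α to the ketone and can be equilibrated toward the trans-2,3-disubstituted cycloheptanone before ring closure.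

Step 10
Reactants: 16 (2S,3R,4S,5R)-2-allyl-4-[(tert-butyldimethylsilyl)oxy]-5-[(2S)-1-[(tert-butyldimethylsilyl)oxy]propan-2-yl]-3-(prop-1-en-2-yl)cycloheptan-1-one
Product: 17 (3aR,4S,5R,8aS)-4-[(tert-butyldimethylsilyl)oxy]-5-[(2S)-1-[(tert-butyldimethylsilyl)oxy]propan-2-yl]-3-methyl-3a,4,5,6,7,8a-hexahydroazulen-8(1H)-one
Conditions: second-generation Grubbs catalyst (5 mol %), CH2Cl2, 40 °C
Reagents that add atoms: none
Why: Ring-closing metathesis of the allyl and isopropenyl groups closes the cyclopentene at C2=C3 with loss of ethene; five-membered ring formation is fast and the trans ring fusion is already fixed.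

Step 11
Reactants: 17 (3aR,4S,5R,8aS)-4-[(tert-butyldimethylsilyl)oxy]-5-[(2S)-1-[(tert-butyldimethylsilyl)oxy]propan-2-yl]-3-methyl-3a,4,5,6,7,8a-hexahydroazulen-8(1H)-one
Product: 19 (7S)-7-hydroxy derivative of 17, via potassium enolate 18 (not isolated)
Conditions: KN(SiMe3)2, THF, −78 °C; then 2-(phenylsulfonyl)-3-phenyloxaziridine, −78 °C; aq. NH4Cl
Reagents that add atoms: 2-(phenylsulfonyl)-3-phenyloxaziridine, O=S(=O)(c1ccccc1)N1OC1c1ccccc1
Why: Kinetic deprotonation should occur at the C7 methylene and not at the tertiary ring-fusion C8a–H, and the N-sulfonyloxaziridine (Davis oxidation) should transfer oxygen to the enolate face opposite the C5 side chain and the C4 silyloxy group, giving the (7S) alcohol trans to the C4 oxygen.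

Step 12
Reactants: 19 (7S)-7-hydroxy derivative of 17
Product: 20 (7S)-7-[(tert-butyldimethylsilyl)oxy] derivative of 17
Conditions: TBSOTf, 2,6-lutidine, CH2Cl2, −78 °C
Reagents that add atoms: tert-butyldimethylsilyl trifluoromethanesulfonate, CC(C)(C)[Si](C)(C)OS(=O)(=O)C(F)(F)F
Why: Low-temperature silylation of the α-hydroxy ketone is much faster than enol silane formation, and it blocks C7–OH for the later acetylation.

Step 13
Reactants: 20 (7S)-7-[(tert-butyldimethylsilyl)oxy] derivative of 17
Product: 21 (3aR,4S,5R,7S,8aS)-4,7-bis[(tert-butyldimethylsilyl)oxy]-5-[(2S)-1-[(tert-butyldimethylsilyl)oxy]propan-2-yl]-3-methyl-8-methylidene-1,3a,4,5,6,7,8,8a-octahydroazulene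
Conditions: Zn, CH2Br2, TiCl4, THF/CH2Cl2, 0 °C → rt
Reagents that add atoms: dibromomethane, BrCBr
Why: Takai–Lombardo methylenation is non-basic, so the hindered α-silyloxy ketone should be converted to the exocyclic methylene without epimerization at C7 or C8a.

Step 14
Reactants: 21 (3aR,4S,5R,7S,8aS)-4,7-bis[(tert-butyldimethylsilyl)oxy]-5-[(2S)-1-[(tert-butyldimethylsilyl)oxy]propan-2-yl]-3-methyl-8-methylidene-1,3a,4,5,6,7,8,8a-octahydroazulene
Product: 22 (2S)-2-[(3aR,4S,5R,7S,8aS)-4,7-bis[(tert-butyldimethylsilyl)oxy]-3-methyl-8-methylidene-1,3a,4,5,6,7,8,8a-octahydroazulen-5-yl]propan-1-ol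
Conditions: HF·pyridine, pyridine, THF, 0 °C
Reagents that add atoms: none
Why: Buffered HF·pyridine cleaves the unhindered primary silyl ether much faster than the two secondary ones (selective desilylation).

Step 15
Reactants: 22 (2S)-2-[(3aR,4S,5R,7S,8aS)-4,7-bis[(tert-butyldimethylsilyl)oxy]-3-methyl-8-methylidene-1,3a,4,5,6,7,8,8a-octahydroazulen-5-yl]propan-1-ol
Product: 23 (2S)-2-[(3aR,4S,5R,7S,8aS)-4,7-bis[(tert-butyldimethylsilyl)oxy]-3-methyl-8-methylidene-1,3a,4,5,6,7,8,8a-octahydroazulen-5-yl]propanal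
Conditions: Dess–Martin periodinane, NaHCO3, CH2Cl2, 0 °C → rt
Reagents that add atoms: none
Why: Buffered Dess–Martin oxidation should give the α-branched aldehyde without epimerization at C1′; the aldehyde is used at once.

Step 16
Reactants: 24 3-methylbut-3-en-2-one
Product: 25 trimethyl[(3-methylbuta-1,3-dien-2-yl)oxy]silane
Conditions: LiN(iPr)2, THF, −78 °C; then Me3SiCl
Reagents that add atoms: chlorotrimethylsilane, C[Si](C)(C)Cl
Why: Kinetic deprotonation of the methyl group and O-silylation gives the cross-conjugated enol silane of methyl isopropenyl ketone.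

Step 17
Reactants: 23 (2S)-2-[(3aR,4S,5R,7S,8aS)-4,7-bis[(tert-butyldimethylsilyl)oxy]-3-methyl-8-methylidene-1,3a,4,5,6,7,8,8a-octahydroazulen-5-yl]propanal; 25 trimethyl[(3-methylbuta-1,3-dien-2-yl)oxy]silane
Product: 26 (5S,6S)-6-[(3aR,4S,5R,7S,8aS)-4,7-bis[(tert-butyldimethylsilyl)oxy]-3-methyl-8-methylidene-1,3a,4,5,6,7,8,8a-octahydroazulen-5-yl]-5-hydroxy-2-methylhept-1-en-3-one
Conditions: BF3·OEt2, CH2Cl2, −78 °C
Reagents that add atoms: none
Why: Mukaiyama aldol addition through an open transition state: the enol silane attacks the BF3-activated aldehyde under Felkin–Anh control of the α-methyl centre (ring carbon C5 as the large group), which should give the 1′,2′-syn adduct with (S)-C2′.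

Step 18
Reactants: 26 (5S,6S)-6-[(3aR,4S,5R,7S,8aS)-4,7-bis[(tert-butyldimethylsilyl)oxy]-3-methyl-8-methylidene-1,3a,4,5,6,7,8,8a-octahydroazulen-5-yl]-5-hydroxy-2-methylhept-1-en-3-one
Product: 27 (2S,3S)-2-[(3aR,4S,5R,7S,8aS)-4,7-bis[(tert-butyldimethylsilyl)oxy]-3-methyl-8-methylidene-1,3a,4,5,6,7,8,8a-octahydroazulen-5-yl]-6-methyl-5-oxohept-6-en-3-yl acetate
Conditions: Ac2O, pyridine, DMAP (cat.), CH2Cl2, 0 °C
Reagents that add atoms: acetic anhydride, CC(=O)OC(C)=O
Why: DMAP-catalysed acetylation of the only free hydroxyl at low temperature places the acetate on C2′ before the second side-chain hydroxyl exists, and the mild conditions keep β-elimination to the dienone in check.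

Step 19
Reactants: 27 (2S,3S)-2-[(3aR,4S,5R,7S,8aS)-4,7-bis[(tert-butyldimethylsilyl)oxy]-3-methyl-8-methylidene-1,3a,4,5,6,7,8,8a-octahydroazulen-5-yl]-6-methyl-5-oxohept-6-en-3-yl acetate
Product: 28 (2S,3S,5R)-2-[(3aR,4S,5R,7S,8aS)-4,7-bis[(tert-butyldimethylsilyl)oxy]-3-methyl-8-methylidene-1,3a,4,5,6,7,8,8a-octahydroazulen-5-yl]-5-hydroxy-6-methylhept-6-en-3-yl acetate
Conditions: (S)-2-methyl-CBS-oxazaborolidine (0.5 equiv), catecholborane, toluene, −78 °C
Reagents that add atoms: none
Why: Corey–Bakshi–Shibata reduction: with the isopropenyl group as the large substituent the (S)-oxazaborolidine should deliver hydride to give the (R)-allylic alcohol (2′,4′-syn) under reagent control, and catecholborane leaves the acetate and the alkenes untouched.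

Step 20
Reactants: 28 (2S,3S,5R)-2-[(3aR,4S,5R,7S,8aS)-4,7-bis[(tert-butyldimethylsilyl)oxy]-3-methyl-8-methylidene-1,3a,4,5,6,7,8,8a-octahydroazulen-5-yl]-5-hydroxy-6-methylhept-6-en-3-yl acetate
Product: 29 (2S,3S,5R)-2-[(3aR,4S,5R,7S,8aS)-4,7-dihydroxy-3-methyl-8-methylidene-1,3a,4,5,6,7,8,8a-octahydroazulen-5-yl]-5-hydroxy-6-methylhept-6-en-3-yl acetate (CNP0281601.4)
Conditions: HF·pyridine, pyridine, THF, 0 °C → rt
Reagents that add atoms: none
Why: Fluoride cleavage of the two secondary silyl ethers under buffered, mildly acidic conditions should avoid acetate migration or hydrolysis and gives the target.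

**Compound list**

1 | cycloheptene | C1=CCCCCC1 | starting material
2 | (±)-cyclohept-2-en-1-yl benzoate | O=C(OC1C=CCCCC1)c1ccccc1 | intermediate
3 | dimethyl 2-methylpropanedioate (dimethyl methylmalonate) | COC(=O)C(C)C(=O)OC | starting material
4 | dimethyl 2-[(1S)-cyclohept-2-en-1-yl]-2-methylpropanedioate | COC(=O)C(C)(C(=O)OC)[C@H]1CCCCC=C1 | intermediate
5 | 2-[(1S)-cyclohept-2-en-1-yl]propanoic acid, both C2 epimers | OC(=O)C(C)[C@H]1CCCCC=C1 | intermediate
6 | phenylselanyl lactone: cis-fused 3-methyl-8-(phenylselanyl)octahydro-2H-cyclohepta[b]furan-2-one, Se trans to the ring oxygen, both C3 epimers | O=C2C(C)[C@H]1CCCC[C@H]([Se]c3ccccc3)[C@H]1O2 | intermediate (not isolated)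
7 | (3aR,8aR)-3-methyl-3,3a,4,5,6,8a-hexahydro-2H-cyclohepta[b]furan-2-one, both C3 epimers | O=C2C(C)[C@H]1CCCC=C[C@H]1O2 | intermediate
8 | lithium enolate of 7 | [Li]OC2=C(C)[C@H]1CCCC=C[C@H]1O2 | intermediate (not isolated)
9 | (3S,3aR,8aR)-3-methyl-3,3a,4,5,6,8a-hexahydro-2H-cyclohepta[b]furan-2-one (methyl on the concave face) | O=C2[C@@H](C)[C@H]1CCCC=C[C@H]1O2 | intermediate
10 | (1R,7R)-7-[(2S)-1-hydroxypropan-2-yl]cyclohept-2-en-1-ol | OC[C@@H](C)[C@H]1CCCC=C[C@H]1O | intermediate
11 | bis(tert-butyldimethylsilyl) ether of 10 | CC(C)(C)[Si](C)(C)OC[C@@H](C)[C@H]1CCCC=C[C@H]1O[Si](C)(C)C(C)(C)C | intermediate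
12 | (4R,5R)-4-[(tert-butyldimethylsilyl)oxy]-5-[(2S)-1-[(tert-butyldimethylsilyl)oxy]propan-2-yl]cyclohept-2-en-1-one | CC(C)(C)[Si](C)(C)OC[C@@H](C)[C@H]1CCC(=O)C=C[C@H]1O[Si](C)(C)C(C)(C)C | intermediate
13 | isopropenylmagnesium bromide (prop-1-en-2-ylmagnesium bromide) | C=C(C)[Mg]Br | starting material
14 | allyl iodide (3-iodoprop-1-ene) | C=CCI | starting material
15 | bromomagnesium enolate of the 1,4-adduct (enolate C8=C8a, isopropenyl at C3a anti to the C4 silyloxy group) | CC(C)(C)[Si](C)(C)OC[C@@H](C)[C@H]1CCC(O[Mg]Br)=C[C@H](C(C)=C)[C@H]1O[Si](C)(C)C(C)(C)C | intermediate (not isolated)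
16 | (2S,3R,4S,5R)-2-allyl-4-[(tert-butyldimethylsilyl)oxy]-5-[(2S)-1-[(tert-butyldimethylsilyl)oxy]propan-2-yl]-3-(prop-1-en-2-yl)cycloheptan-1-one | CC(C)(C)[Si](C)(C)OC[C@@H](C)[C@H]1CCC(=O)[C@@H](CC=C)[C@H](C(C)=C)[C@H]1O[Si](C)(C)C(C)(C)C | intermediate
17 | (3aR,4S,5R,8aS)-4-[(tert-butyldimethylsilyl)oxy]-5-[(2S)-1-[(tert-butyldimethylsilyl)oxy]propan-2-yl]-3-methyl-3a,4,5,6,7,8a-hexahydroazulen-8(1H)-one (trans-fused) | CC(C)(C)[Si](C)(C)OC[C@@H](C)[C@H]1CCC(=O)[C@H]2CC=C(C)[C@@H]2[C@H]1O[Si](C)(C)C(C)(C)C | intermediate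
18 | potassium enolate of 17 (C7=C8) | CC(C)(C)[Si](C)(C)OC[C@@H](C)[C@H]1CC=C(O[K])[C@H]2CC=C(C)[C@@H]2[C@H]1O[Si](C)(C)C(C)(C)C | intermediate (not isolated)
19 | (3aR,4S,5R,7S,8aS)-4-[(tert-butyldimethylsilyl)oxy]-5-[(2S)-1-[(tert-butyldimethylsilyl)oxy]propan-2-yl]-7-hydroxy-3-methyl-3a,4,5,6,7,8a-hexahydroazulen-8(1H)-one | CC(C)(C)[Si](C)(C)OC[C@@H](C)[C@H]1C[C@H](O)C(=O)[C@H]2CC=C(C)[C@@H]2[C@H]1O[Si](C)(C)C(C)(C)C | intermediate
20 | (3aR,4S,5R,7S,8aS)-4,7-bis[(tert-butyldimethylsilyl)oxy]-5-[(2S)-1-[(tert-butyldimethylsilyl)oxy]propan-2-yl]-3-methyl-3a,4,5,6,7,8a-hexahydroazulen-8(1H)-one | CC(C)(C)[Si](C)(C)OC[C@@H](C)[C@H]1C[C@H](O[Si](C)(C)C(C)(C)C)C(=O)[C@H]2CC=C(C)[C@@H]2[C@H]1O[Si](C)(C)C(C)(C)C | intermediate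
21 | (3aR,4S,5R,7S,8aS)-4,7-bis[(tert-butyldimethylsilyl)oxy]-5-[(2S)-1-[(tert-butyldimethylsilyl)oxy]propan-2-yl]-3-methyl-8-methylidene-1,3a,4,5,6,7,8,8a-octahydroazulene | CC(C)(C)[Si](C)(C)OC[C@@H](C)[C@H]1C[C@H](O[Si](C)(C)C(C)(C)C)C(=C)[C@H]2CC=C(C)[C@@H]2[C@H]1O[Si](C)(C)C(C)(C)C | intermediate
22 | (2S)-2-[(3aR,4S,5R,7S,8aS)-4,7-bis[(tert-butyldimethylsilyl)oxy]-3-methyl-8-methylidene-1,3a,4,5,6,7,8,8a-octahydroazulen-5-yl]propan-1-ol | OC[C@@H](C)[C@H]1C[C@H](O[Si](C)(C)C(C)(C)C)C(=C)[C@H]2CC=C(C)[C@@H]2[C@H]1O[Si](C)(C)C(C)(C)C | intermediate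
23 | (2S)-2-[(3aR,4S,5R,7S,8aS)-4,7-bis[(tert-butyldimethylsilyl)oxy]-3-methyl-8-methylidene-1,3a,4,5,6,7,8,8a-octahydroazulen-5-yl]propanal | O=C[C@@H](C)[C@H]1C[C@H](O[Si](C)(C)C(C)(C)C)C(=C)[C@H]2CC=C(C)[C@@H]2[C@H]1O[Si](C)(C)C(C)(C)C | intermediate
24 | 3-methylbut-3-en-2-one | CC(=O)C(C)=C | starting material
25 | trimethyl[(3-methylbuta-1,3-dien-2-yl)oxy]silane | C=C(C)C(=C)O[Si](C)(C)C | intermediate
26 | (5S,6S)-6-[(3aR,4S,5R,7S,8aS)-4,7-bis[(tert-butyldimethylsilyl)oxy]-3-methyl-8-methylidene-1,3a,4,5,6,7,8,8a-octahydroazulen-5-yl]-5-hydroxy-2-methylhept-1-en-3-one | C=C(C)C(=O)C[C@H](O)[C@@H](C)[C@H]1C[C@H](O[Si](C)(C)C(C)(C)C)C(=C)[C@H]2CC=C(C)[C@@H]2[C@H]1O[Si](C)(C)C(C)(C)C | intermediate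
27 | (2S,3S)-2-[(3aR,4S,5R,7S,8aS)-4,7-bis[(tert-butyldimethylsilyl)oxy]-3-methyl-8-methylidene-1,3a,4,5,6,7,8,8a-octahydroazulen-5-yl]-6-methyl-5-oxohept-6-en-3-yl acetate | C=C(C)C(=O)C[C@H](OC(C)=O)[C@@H](C)[C@H]1C[C@H](O[Si](C)(C)C(C)(C)C)C(=C)[C@H]2CC=C(C)[C@@H]2[C@H]1O[Si](C)(C)C(C)(C)C | intermediate
28 | (2S,3S,5R)-2-[(3aR,4S,5R,7S,8aS)-4,7-bis[(tert-butyldimethylsilyl)oxy]-3-methyl-8-methylidene-1,3a,4,5,6,7,8,8a-octahydroazulen-5-yl]-5-hydroxy-6-methylhept-6-en-3-yl acetate | C=C(C)[C@H](O)C[C@H](OC(C)=O)[C@@H](C)[C@H]1C[C@H](O[Si](C)(C)C(C)(C)C)C(=C)[C@H]2CC=C(C)[C@@H]2[C@H]1O[Si](C)(C)C(C)(C)C | intermediate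
29 | (2S,3S,5R)-2-[(3aR,4S,5R,7S,8aS)-4,7-dihydroxy-3-methyl-8-methylidene-1,3a,4,5,6,7,8,8a-octahydroazulen-5-yl]-5-hydroxy-6-methylhept-6-en-3-yl acetate | C=C(C)[C@H](O)C[C@H](OC(C)=O)[C@@H](C)[C@H]1C[C@H](O)C(=C)[C@H]2CC=C(C)[C@@H]2[C@H]1O | target

**Step count and risks**

Total steps: 20. Longest linear sequence: 19 steps (steps 1–15 and 17–20; step 16 is a one-step side branch).

Steps most likely to fail:

Step 9 (key step). What may go wrong: proton exchange between the bromomagnesium enolate and ketone already allylated, or slow C-allylation of the hindered enolate, so that regiocontrol is lost and polyallylated or merely protonated 1,4-adduct forms; 1,2-addition of excess Grignard reagent to the product on warming is a further possibility. Fallback, setting out from 12 and coming back at 16: the same copper-catalysed isopropenyl addition is quenched with allyl chloroformate instead of allyl iodide, which traps the enolate on oxygen as the allyl enol carbonate F1. Treatment of F1 with Pd(PPh3)4 in THF at room temperature then effects decarboxylative allylation (Tsuji allylation). The palladium enolate and the π-allyl fragment are generated as an ion pair at the defined enolate position and should recombine at C8a anti to the isopropenyl group, giving 16.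

Step 11. What may go wrong: insufficient facial selectivity in the oxygen transfer to the enolate, so that the hydroxyl is delivered mainly to the face of the C5 side chain, or partial enolate equilibration toward C8a with erosion of the trans ring fusion. Fallback, setting out from 17 and coming back at 19: the hydroxylation is run as before and the wrongly configured alcohol, the C7 epimer of 19 F2, is carried on. Mitsunobu inversion with 4-nitrobenzoic acid, PPh3 and diisopropyl azodicarboxylate in toluene gives the inverted ester, the 7-(4-nitrobenzoate) of 19 F3. Mild methanolysis (K2CO3, MeOH, 0 °C) then releases 19.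

Step 8. What may go wrong: competing hydrogen abstraction at the silyloxy-bearing C4 position, oxygen delivery with shift of the double bond, or over-oxidation. Fallback, setting out from 11 and coming back at 12: allylic hydroxylation with catalytic SeO2 and t-BuOOH in CH2Cl2 proceeds by an ene reaction followed by a [2,3]-shift, which returns the double bond to its original place. The inductively deactivated C4–H should be disfavoured in the ene step, so the product should be the C8 allylic alcohol F4 (either carbinol epimer). Oxidation of F4 with MnO2 in CH2Cl2 gives enone 12.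

**Further compounds**

F1 | step 9 | allyl enol carbonate of the 1,4-adduct (C8 enol O-allyloxycarbonyl, double bond C8=C8a) | CC(C)(C)[Si](C)(C)OC[C@@H](C)[C@H]1CCC(OC(=O)OCC=C)=C[C@H](C(C)=C)[C@H]1O[Si](C)(C)C(C)(C)C
F2 | step 11 | C7 epimer of 19 ((7R)-7-hydroxy ketone) | CC(C)(C)[Si](C)(C)OC[C@@H](C)[C@H]1C[C@@H](O)C(=O)[C@H]2CC=C(C)[C@@H]2[C@H]1O[Si](C)(C)C(C)(C)C
F3 | step 11 | 7-(4-nitrobenzoate) of 19 | CC(C)(C)[Si](C)(C)OC[C@@H](C)[C@H]1C[C@H](OC(=O)c3ccc(cc3)[N+](=O)[O-])C(=O)[C@H]2CC=C(C)[C@@H]2[C@H]1O[Si](C)(C)C(C)(C)C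
F4 | step 8 | C8 allylic alcohol: (4R,5R)-4-[(tert-butyldimethylsilyl)oxy]-5-[(2S)-1-[(tert-butyldimethylsilyl)oxy]propan-2-yl]cyclohept-2-en-1-ol, either carbinol epimer | CC(C)(C)[Si](C)(C)OC[C@@H](C)[C@H]1CCC(O)C=C[C@H]1O[Si](C)(C)C(C)(C)C
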